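**Strategy.** The route rests on disconnecting the side chain between C6′ (CH2) and C7′ (the methyl-bearing carbon; primed numbers count the tridecyl chain from the cyclohexenone ring). The key step exploits the C8′ hydroxyl next to C7′. The C7′ methyl is carried as the exocyclic methylene of a 2-bromoallylic alcohol, so a B-alkyl Suzuki–Miyaura coupling with the alkylborane from the terminal alkene of the ring fragment forges C6′–C7′ in one operation. The C8′ hydroxyl then directs hydrogenation of the methylene to the anti methyl group. The ring enone and tertiary alcohol travel as an allylic dimethyl ketal and a silyl ether.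

Key step: step 12

Assumption: 2-bromoprop-2-enal (18) and 4-methoxybenzyl chloromethyl ether are taken as purchasable reagents.

**Ring fragment**

Step 1
Reactants: 1 (R)-β-citronellene [(3R)-3,7-dimethylocta-1,6-diene]
Product: 3 (4R)-4-methylhex-5-en-1-ol, via (4R)-4-methylhex-5-enal 2 (not isolated)
Conditions: O3 (1.0 equiv), CH2Cl2–MeOH, −78 °C; then NaBH4, −78 → 0 °C
Reagents that add atoms: ozone, [O-][O+]=O
Why: Ozone reacts far faster with the electron-rich trisubstituted alkene than with the monosubstituted one (chemoselective ozonolysis), and the borohydride work-up reduces the aldehyde to the primary alcohol while the methyl-bearing stereocentre from the chiral pool (later C4′) is untouched.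

Step 2
Reactants: 3 (4R)-4-methylhex-5-en-1-ol
Product: 4 (3R)-6-iodo-3-methylhex-1-ene
Conditions: I2, PPh3, imidazole, CH2Cl2, 0 °C → rt
Reagents that add atoms: iodine, II
Why: Appel iodination turns the primary alcohol into the iodide under neutral conditions that leave the alkene and the stereocentre alone.

Step 3
Reactants: 5 4,4-dimethoxycyclohexa-2,5-dien-1-one
Product: 6 (5R)-5-ethyl-4,4-dimethoxycyclohex-2-en-1-one
Conditions: Et2Zn, Cu(OTf)2 (2 mol%), (S)-BINOL-derived phosphoramidite of bis[(R)-1-phenylethyl]amine (4 mol%), toluene, −25 °C; aq. NH4Cl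
Reagents that add atoms: diethylzinc, CC[Zn]CC
Why: Copper-catalysed asymmetric conjugate addition: the chiral phosphoramidite–copper ethyl species distinguishes the enantiotopic alkene faces of the prochiral dienone and sets the ethyl-bearing centre (later ring C6) as R, the ligand antipode being chosen by analogy with its sense of induction on cyclohex-2-enone and exchanged for its enantiomer should the opposite sense be found.

Step 4
Reactants: 6 (5R)-5-ethyl-4,4-dimethoxycyclohex-2-en-1-one
Product: 8 (5R,6R)-5-ethyl-4,4-dimethoxy-6-methylcyclohex-2-en-1-one, via lithium enolate 7 (not isolated)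
Conditions: LiN(i-Pr)2, THF, −78 °C; then MeI, −78 → −20 °C
Reagents that add atoms: iodomethane, CI
Why: Deprotonation is possible only at C6 because C4 is a ketal carbon, and the cross-conjugated lithium enolate is methylated mainly trans to the C5 ethyl group (enolate alkylation); this C6 configuration is erased again in step 5.

Step 5
Reactants: 8 (5R,6R)-5-ethyl-4,4-dimethoxy-6-methylcyclohex-2-en-1-one; 4 (3R)-6-iodo-3-methylhex-1-ene
Product: 10 (5R,6R)-5-ethyl-4,4-dimethoxy-6-methyl-6-[(4R)-4-methylhex-5-en-1-yl]cyclohex-2-en-1-one, via lithium enolate 9 (not isolated)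
Conditions: LiN(i-Pr)2, THF, −78 °C; then 4 (2 equiv), DMPU, −78 → 0 °C
Reagents that add atoms: none
Why: Enolate alkylation creates the quaternary centre: in the tetrasubstituted enolate the C5 ethyl group sits pseudoaxial to avoid allylic strain with the C6 methyl group, so the iodide enters from the opposite face and the side chain ends up trans to ethyl (C6 R).

Step 6
Reactants: 10 (5R,6R)-5-ethyl-4,4-dimethoxy-6-methyl-6-[(4R)-4-methylhex-5-en-1-yl]cyclohex-2-en-1-one
Product: 12 triethyl{[(1R,5R,6R)-5-ethyl-4,4-dimethoxy-1,6-dimethyl-6-[(4R)-4-methylhex-5-en-1-yl]cyclohex-2-en-1-yl]oxy}silane, via lithium alkoxide 11 (not isolated)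
Conditions: MeLi, THF, −78 °C; then TESOTf, −78 → 0 °C
Reagents that add atoms: methyllithium, [Li]C; triethylsilyl trifluoromethanesulfonate, CC[Si](CC)(CC)OS(=O)(=O)C(F)(F)F
Why: Carbonyl 1,2-addition to a ketone without enolisable hydrogens: in the half-chair with equatorial ethyl and side chain the axial C6 methyl group blocks its own face, so methyl is delivered anti to the C6 methyl and C5 ethyl groups and the oxygen ends up cis to them (C1 R), and the hindered alkoxide is capped in the flask as its triethylsilyl ether.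

**Polyol fragment**

Step 7
Reactants: 13 (S)-4-benzyl-3-butanoyl-1,3-oxazolidin-2-one
Product: 15 (S)-4-benzyl-3-[(2R)-2-{[(4-methoxybenzyl)oxy]methyl}butanoyl]-1,3-oxazolidin-2-one, via chlorotitanium enolate 14 (not isolated)
Conditions: TiCl4, i-Pr2NEt, CH2Cl2, 0 °C; then 4-methoxybenzyl chloromethyl ether, 0 °C
Reagents that add atoms: 4-methoxybenzyl chloromethyl ether, COc1ccc(COCCl)cc1
Why: Evans alkylation: the chelated chlorotitanium Z-enolate is attacked by the chloromethyl ether on the face opposite the benzyl group, which sets the α-carbon (later C11′) as R.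

Step 8
Reactants: 15 (S)-4-benzyl-3-[(2R)-2-{[(4-methoxybenzyl)oxy]methyl}butanoyl]-1,3-oxazolidin-2-one
Product: 16 S-ethyl (2R)-2-{[(4-methoxybenzyl)oxy]methyl}butanethioate
Conditions: EtSH, n-BuLi, THF, 0 °C
Reagents that add atoms: ethanethiol, CCS
Why: Thiolate cleavage of the N-acyloxazolidinone: the soft, weakly basic lithium ethanethiolate attacks the exocyclic carbonyl of the hindered imide and frees the auxiliary without epimerising the α-centre.

Step 9
Reactants: 16 S-ethyl (2R)-2-{[(4-methoxybenzyl)oxy]methyl}butanethioate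
Product: 17 (3R)-3-{[(4-methoxybenzyl)oxy]methyl}pentan-2-one
Conditions: Me2CuLi (from MeLi and CuI), Et2O, −78 → −40 °C
Reagents that add atoms: lithium dimethylcuprate, [Li+].C[Cu-]C
Why: Acyl substitution of the thioester by the Gilman cuprate stops at the methyl ketone, and the non-basic conditions keep the α-centre intact.

Step 10
Reactants: 17 (3R)-3-{[(4-methoxybenzyl)oxy]methyl}pentan-2-one; 18 2-bromoprop-2-enal
Product: 20 (3S,6R)-2-bromo-3-hydroxy-6-{[(4-methoxybenzyl)oxy]methyl}oct-1-en-5-one, via boron enolate 19 (not isolated)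
Conditions: (c-Hex)2BCl, Et3N, Et2O, −78 → 0 °C; then 18, −78 °C; H2O2, MeOH, pH 7 buffer, 0 °C
Reagents that add atoms: none
Why: Boron-mediated aldol reaction: the amine/chloroborane pair enolises the methyl group only, and the α-stereocentre with its β-benzyl-type ether steers the enol borinate to the aldehyde face that gives the 1,4-syn adduct, so the new carbinol (later C8′) is S.

Step 11
Reactants: 20 (3S,6R)-2-bromo-3-hydroxy-6-{[(4-methoxybenzyl)oxy]methyl}oct-1-en-5-one
Product: 22 (3S,5R,6R)-2-bromo-6-{[(4-methoxybenzyl)oxy]methyl}oct-1-ene-3,5-diol, via diethylborinate 21 (not isolated)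
Conditions: Et2BOMe, THF–MeOH, −78 °C; then NaBH4, −78 °C; H2O2, pH 7 buffer
Reagents that add atoms: none
Why: Narasaka–Prasad reduction: the diethylboron chelate of the β-hydroxy ketone takes up hydride axially and gives the 1,3-syn diol, so the new carbinol (later C10′) is R.

**Fragment union and end game**

Step 12
Reactants: 12 triethyl{[(1R,5R,6R)-5-ethyl-4,4-dimethoxy-1,6-dimethyl-6-[(4R)-4-methylhex-5-en-1-yl]cyclohex-2-en-1-yl]oxy}silane; 22 (3S,5R,6R)-2-bromo-6-{[(4-methoxybenzyl)oxy]methyl}oct-1-ene-3,5-diol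
Product: 24 (2R,3R,5S,9R)-12-[(1R,2R,6R)-6-ethyl-5,5-dimethoxy-1,2-dimethyl-2-(triethylsilyloxy)cyclohex-3-en-1-yl]-2-ethyl-1-[(4-methoxybenzyl)oxy]-9-methyl-6-methylidenedodecane-3,5-diol, via B-alkyl-9-BBN 23 (not isolated)
Conditions: 12, 9-BBN, THF, rt; then 22, Pd(dppf)Cl2 (5 mol%), AsPh3, Cs2CO3, DMF–H2O, rt
Reagents that add atoms: none
Why: 9-BBN hydroborates only the monosubstituted terminal alkene of 12, since the ring alkene lies between two fully substituted carbons, and places boron on the terminal carbon (later C6′). Zerovalent palladium then inserts into the C–Br bond of 22, the base-activated primary B-alkyl group is transferred to palladium, and reductive elimination forms the C6′–C7′ bond; the closest known reaction type is the B-alkyl Suzuki–Miyaura coupling of 2-bromoalk-1-enes. No ring is closed. No stereocentre is formed in this step: C7′ emerges as the sp2 carbon of a 1,1-disubstituted allylic alcohol, and its configuration is set in step 13 under control of the adjacent hydroxyl group. The step needs chemoselectivity (terminal alkene before ring alkene, coupling before β-hydride elimination of the alkylpalladium species), which the hindered ring alkene and the wide bite angle of dppf secure, and it tolerates the free diol, the ketal and the silyl ether because the base is mild and aqueous.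

Step 13
Reactants: 24 the 6-methylidene diol from step 12
Product: 25 (2R,3R,5S,6R,9R)-12-[(1R,2R,6R)-6-ethyl-5,5-dimethoxy-1,2-dimethyl-2-(triethylsilyloxy)cyclohex-3-en-1-yl]-2-ethyl-1-[(4-methoxybenzyl)oxy]-6,9-dimethyldodecane-3,5-diol
Conditions: [Rh(nbd)(dppb)]BF4 (10 mol%), H2 (60 bar), CH2Cl2, rt
Reagents that add atoms: none
Why: Hydroxyl-directed hydrogenation: the cationic rhodium catalyst binds the allylic hydroxyl (C8′) and delivers hydrogen to the methylene face exposed in the conformer of least allylic strain, which gives the anti hydroxyl/methyl relationship (C7′ R), while the hindered ring alkene, which has no free hydroxyl next to it, is not reduced.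

Step 14
Reactants: 25 the 6,9-dimethyl diol from step 13
Product: 26 (2R,3R,5S,6R,9R)-12-[(1R,2R,6R)-6-ethyl-5,5-dimethoxy-1,2-dimethyl-2-(triethylsilyloxy)cyclohex-3-en-1-yl]-2-ethyl-6,9-dimethyldodecane-1,3,5-triol
Conditions: DDQ, CH2Cl2–pH 7 buffer, 0 °C
Reagents that add atoms: none
Why: Oxidative cleavage of the 4-methoxybenzyl ether by DDQ (benzylic hydride abstraction, then hydrolysis of the oxocarbenium ion) frees the primary alcohol; any benzylidene acetal formed with the neighbouring hydroxyl is hydrolysed in step 15.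

Step 15
Reactants: 26 the ketal-protected triol from step 14
Product: 27 (4R,5R,6R)-5-[(4R,7R,8S,10R,11R)-8,10-dihydroxy-11-(hydroxymethyl)-4,7-dimethyltridecyl]-6-ethyl-4-hydroxy-4,5-dimethylcyclohex-2-en-1-one (target)
Conditions: 1 M aq. HCl, THF, 0 °C → rt
Reagents that add atoms: water, O
Why: Acid hydrolysis removes the dimethyl ketal, which reveals the enone, and the triethylsilyl ether; the ethyl-bearing centre next to the new ketone already has the more stable configuration, trans to the side chain, so it is not at risk.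

**Compound list**

1 | (R)-β-citronellene, (3R)-3,7-dimethylocta-1,6-diene | C=C[C@H](C)CCC=C(C)C | starting material
2 | (4R)-4-methylhex-5-enal | C=C[C@H](C)CCC=O | intermediate
3 | (4R)-4-methylhex-5-en-1-ol | C=C[C@H](C)CCCO | intermediate
4 | (3R)-6-iodo-3-methylhex-1-ene | C=C[C@H](C)CCCI | intermediate
5 | 4,4-dimethoxycyclohexa-2,5-dien-1-one | COC1(OC)C=CC(=O)C=C1 | starting material
6 | (5R)-5-ethyl-4,4-dimethoxycyclohex-2-en-1-one | O=C1C=CC(OC)(OC)[C@H](CC)C1 | intermediate
7 | lithium enolate of 6, lithium (3R)-3-ethyl-4,4-dimethoxycyclohexa-1,5-dien-1-olate | [Li]OC1=C[C@@H](CC)C(OC)(OC)C=C1 | intermediate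
8 | (5R,6R)-5-ethyl-4,4-dimethoxy-6-methylcyclohex-2-en-1-one (methyl trans to ethyl) | C[C@@H]1[C@@H](CC)C(OC)(OC)C=CC1=O | intermediate
9 | lithium enolate of 8, lithium (3R)-3-ethyl-4,4-dimethoxy-2-methylcyclohexa-1,5-dien-1-olate | [Li]OC1=C(C)[C@@H](CC)C(OC)(OC)C=C1 | intermediate
10 | (5R,6R)-5-ethyl-4,4-dimethoxy-6-methyl-6-[(4R)-4-methylhex-5-en-1-yl]cyclohex-2-en-1-one | C=C[C@H](C)CCC[C@]1(C)[C@@H](CC)C(OC)(OC)C=CC1=O | intermediate
11 | lithium (1R,5R,6R)-5-ethyl-4,4-dimethoxy-1,6-dimethyl-6-[(4R)-4-methylhex-5-en-1-yl]cyclohex-2-en-1-olate | C=C[C@H](C)CCC[C@]1(C)[C@@H](CC)C(OC)(OC)C=C[C@@]1(C)O[Li] | intermediate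
12 | triethyl{[(1R,5R,6R)-5-ethyl-4,4-dimethoxy-1,6-dimethyl-6-[(4R)-4-methylhex-5-en-1-yl]cyclohex-2-en-1-yl]oxy}silane | C=C[C@H](C)CCC[C@]1(C)[C@@H](CC)C(OC)(OC)C=C[C@@]1(C)O[Si](CC)(CC)CC | intermediate
13 | (S)-4-benzyl-3-butanoyl-1,3-oxazolidin-2-one | CCCC(=O)N1[C@@H](Cc2ccccc2)COC1=O | starting material
14 | chlorotitanium (Z)-enolate of 13 | CC/C=C(\O[Ti](Cl)(Cl)Cl)N1[C@@H](Cc2ccccc2)COC1=O | intermediate
15 | (S)-4-benzyl-3-[(2R)-2-{[(4-methoxybenzyl)oxy]methyl}butanoyl]-1,3-oxazolidin-2-one | CC[C@H](COCc1ccc(OC)cc1)C(=O)N1[C@@H](Cc2ccccc2)COC1=O | intermediate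
16 | S-ethyl (2R)-2-{[(4-methoxybenzyl)oxy]methyl}butanethioate | CC[C@H](COCc1ccc(OC)cc1)C(=O)SCC | intermediate
17 | (3R)-3-{[(4-methoxybenzyl)oxy]methyl}pentan-2-one | CC[C@H](COCc1ccc(OC)cc1)C(C)=O | intermediate
18 | 2-bromoprop-2-enal (2-bromoacrolein) | C=C(Br)C=O | starting material
19 | dicyclohexylboron enolate of 17, (3R)-3-{[(4-methoxybenzyl)oxy]methyl}pent-1-en-2-yl dicyclohexylborinate | CC[C@H](COCc1ccc(OC)cc1)C(=C)OB(C1CCCCC1)C1CCCCC1 | intermediate
20 | (3S,6R)-2-bromo-3-hydroxy-6-{[(4-methoxybenzyl)oxy]methyl}oct-1-en-5-one | CC[C@H](COCc1ccc(OC)cc1)C(=O)C[C@H](O)C(Br)=C | intermediate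
21 | O-diethylboryl derivative (diethylborinate) of 20 | CC[C@H](COCc1ccc(OC)cc1)C(=O)C[C@H](OB(CC)CC)C(Br)=C | intermediate
22 | (3S,5R,6R)-2-bromo-6-{[(4-methoxybenzyl)oxy]methyl}oct-1-ene-3,5-diol | CC[C@H](COCc1ccc(OC)cc1)[C@H](O)C[C@H](O)C(Br)=C | intermediate
23 | B-alkyl-9-BBN from 12 (9-borabicyclo[3.3.1]nonan-9-yl on the former terminal alkene carbon, all stereocentres as in 12) | B3(C4CCCC3CCC4)CC[C@H](C)CCC[C@]1(C)[C@@H](CC)C(OC)(OC)C=C[C@@]1(C)O[Si](CC)(CC)CC | intermediate
24 | (2R,3R,5S,9R)-12-[(1R,2R,6R)-6-ethyl-5,5-dimethoxy-1,2-dimethyl-2-(triethylsilyloxy)cyclohex-3-en-1-yl]-2-ethyl-1-[(4-methoxybenzyl)oxy]-9-methyl-6-methylidenedodecane-3,5-diol | CC[C@H](COCc1ccc(OC)cc1)[C@H](O)C[C@H](O)C(=C)CC[C@H](C)CCC[C@]1(C)[C@@H](CC)C(OC)(OC)C=C[C@@]1(C)O[Si](CC)(CC)CC | intermediate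
25 | (2R,3R,5S,6R,9R)-12-[(1R,2R,6R)-6-ethyl-5,5-dimethoxy-1,2-dimethyl-2-(triethylsilyloxy)cyclohex-3-en-1-yl]-2-ethyl-1-[(4-methoxybenzyl)oxy]-6,9-dimethyldodecane-3,5-diol | CC[C@H](COCc1ccc(OC)cc1)[C@H](O)C[C@H](O)[C@H](C)CC[C@H](C)CCC[C@]1(C)[C@@H](CC)C(OC)(OC)C=C[C@@]1(C)O[Si](CC)(CC)CC | intermediate
26 | (2R,3R,5S,6R,9R)-12-[(1R,2R,6R)-6-ethyl-5,5-dimethoxy-1,2-dimethyl-2-(triethylsilyloxy)cyclohex-3-en-1-yl]-2-ethyl-6,9-dimethyldodecane-1,3,5-triol | CC[C@H](CO)[C@H](O)C[C@H](O)[C@H](C)CC[C@H](C)CCC[C@]1(C)[C@@H](CC)C(OC)(OC)C=C[C@@]1(C)O[Si](CC)(CC)CC | intermediate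
27 | (4R,5R,6R)-5-[(4R,7R,8S,10R,11R)-8,10-dihydroxy-11-(hydroxymethyl)-4,7-dimethyltridecyl]-6-ethyl-4-hydroxy-4,5-dimethylcyclohex-2-en-1-one | CC[C@H](CO)[C@H](O)C[C@H](O)[C@H](C)CC[C@H](C)CCC[C@]1(C)[C@@H](CC)C(=O)C=C[C@@]1(C)O | target

**Step count.** Total: 15 steps. Longest linear sequence: 9 steps (steps 7–15, from 13).

**Steps most likely to fail**

Step 5. The fully substituted enolate 9 may react too slowly with the unactivated primary iodide, so that proton exchange and O-alkylation take over. The fallback sets out from alcohol 3 and ketone 8 and comes back at 10. Alcohol 3 is converted (Tf2O, 2,6-lutidine, CH2Cl2, −78 °C) into (4R)-4-methylhex-5-en-1-yl trifluoromethanesulfonate F1. F1 is added cold to the potassium enolate of 8 (KN(SiMe3)2, THF, −78 °C). A primary triflate alkylates hindered enolates at temperatures where the side reactions are frozen, and the facial bias from the C5 ethyl group is unchanged.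

Step 6. Methyl delivery to the ketone may show poor facial selectivity, or may prefer the face of the C6 methyl group. The fallback sets out from 10 and comes back at 12, and it exchanges the roles of carbon and oxygen. Wittig methylenation (Ph3P=CH2, THF, reflux) should give the 1-methylidene analogue of 10, (5R,6R)-5-ethyl-4,4-dimethoxy-6-methyl-1-methylidene-6-[(4R)-4-methylhex-5-en-1-yl]cyclohex-2-ene F2. Dimethyldioxirane (acetone, −20 °C) should epoxidise the electron-rich exocyclic alkene from the accessible face to the spiro-epoxide (3R,7R,8R)-7-ethyl-6,6-dimethoxy-8-methyl-8-[(4R)-4-methylhex-5-en-1-yl]-1-oxaspiro[2.5]oct-4-ene F3. LiEt3BH (THF, 0 °C) opens F3 at its CH2 terminus to lithium alkoxide 11, which is silylated as in step 6. An electrophilic oxygen donor places oxygen on the face where methyllithium would place carbon, so the two sequences are stereocomplementary.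

Step 13. Hydrogen may be delivered with too little anti preference, or the cationic rhodium catalyst may isomerise the allylic alcohol to the ethyl ketone or begin to reduce the ring alkene. The fallback sets out from 24 and comes back at 25. It is a catalyst-controlled hydrogenation with Ru(OAc)2(BINAP) in MeOH under H2, using the BINAP enantiomer matched to the (S)-carbinol. This catalyst reduces only alkenes held through an allylic hydroxyl and adds its own facial preference to that of the substrate. The fallback forms no compound outside the list (F0).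

**Further compounds**

F1 | step 5 | (4R)-4-methylhex-5-en-1-yl trifluoromethanesulfonate | C=C[C@H](C)CCCOS(=O)(=O)C(F)(F)F
F2 | step 6 | (5R,6R)-5-ethyl-4,4-dimethoxy-6-methyl-1-methylidene-6-[(4R)-4-methylhex-5-en-1-yl]cyclohex-2-ene | C=C[C@H](C)CCC[C@]1(C)[C@@H](CC)C(OC)(OC)C=CC1=C
F3 | step 6 | (3R,7R,8R)-7-ethyl-6,6-dimethoxy-8-methyl-8-[(4R)-4-methylhex-5-en-1-yl]-1-oxaspiro[2.5]oct-4-ene | C=C[C@H](C)CCC[C@]1(C)[C@@H](CC)C(OC)(OC)C=C[C@@]12OC2
F0 | step 13 | none | none
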